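## Retrosynthetic overview

1. Target 10 ⇒ aromatic hydroxy-aldehyde 6 + octadecanoic acid 7: the C7–O ester bond is made by a reagent-controlled acyloxylative dearomatization that sets C7, and the C1–O2 enol-ether bond follows by cyclodehydration.
2. 6 ⇒ lactol 5 by removal of the two O-methyl groups.
3. 5 ⇒ 2,4-dimethoxy-3-methylbenzaldehyde 1 + (R)-propylene oxide 2: the C4a–C4 bond is made by directed ortho-lithiation and epoxide opening, and C3 comes from the chiral pool.
4. Ring order: the carbocycle is the purchased benzene ring, dearomatized in the last step; the pyran ring is closed last, in the same flask.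

Assumption: the C2-symmetric chiral iodoarene 2,2'-[(2-iodo-1,3-phenylene)bis(oxy)]bis[N-(2,4,6-trimethylphenyl)propanamide] is bought and oxidised beforehand (NaBO3·4H2O, AcOH, 45 °C) to its λ3-iodane diacetate ArI(OAc)2, SMILES CC(=O)OI(OC(C)=O)c1c(OC(C)C(=O)Nc2c(C)cc(C)cc2C)cccc1OC(C)C(=O)Nc1c(C)cc(C)cc1C; this reagent preparation is not counted as a step.

Assumption: one enantiomer of the reagent is taken to deliver the carboxylate to the 7R face; a test reaction shows which one.

## Route

Step 1
Reactants: 1 2,4-dimethoxy-3-methylbenzaldehyde; 2 (R)-propylene oxide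
Product: 5 (3R)-6,8-dimethoxy-3,7-dimethyl-3,4-dihydro-1H-isochromen-1-ol, via lithium α-amino alkoxide 3 (not isolated), via C6-lithiated α-amino alkoxide 4 (not isolated)
Conditions: LiN(Me)CH2CH2NMe2 (1.1 equiv, from the amine + n-BuLi), THF, −20 °C; n-BuLi (2.5 equiv), −20 °C, 18 h; 2 (5 equiv), −78 °C → rt; 1 M HCl, 0 °C
Reagents that add atoms: none
Why: Comins-type α-amino alkoxide directed ortho-lithiation, in which the aminal alkoxide 3 masks the aldehyde and its chelating diamine arm directs n-BuLi to C6–H (the 4-OMe, twisted by the flanking 3-methyl, activates C5–H poorly); aryllithium 4 then opens the epoxide by SN2 attack at the unsubstituted CH2, so the (R)-carbinol centre is untouched and becomes C3, and acidic work-up unmasks the aldehyde, which closes to lactol 5.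

Step 2
Reactants: 5 (3R)-6,8-dimethoxy-3,7-dimethyl-3,4-dihydro-1H-isochromen-1-ol
Product: 6 2,4-dihydroxy-6-[(2R)-2-hydroxypropyl]-3-methylbenzaldehyde
Conditions: BBr3 (4 equiv), CH2Cl2, −78 → 0 °C, 2 h; then H2O/THF, NaHCO3
Reagents that add atoms: none
Why: Lewis-acid aryl methyl ether cleavage, in which BBr3 ionises the lactol to a 6,8-dimethoxy-isochromenylium ion whose oxonium-like O-methyl groups are removed by bromide (SN2 at methyl) much faster than the secondary C3–O bond can be attacked at or below 0 °C; hydrolysis returns the free resorcinol aldehyde with C3 unchanged.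

Step 3
Reactants: 6 2,4-dihydroxy-6-[(2R)-2-hydroxypropyl]-3-methylbenzaldehyde; 7 octadecanoic acid
Product: 10 (3R,7R)-3,7-dimethyl-6,8-dioxo-4,6,7,8-tetrahydro-3H-isochromen-7-yl octadecanoate, via aryl-λ3-iodane bis(octadecanoate) 8 (not isolated), via o-quinol octadecanoate 9 (not isolated)
Conditions: ArI(OAc)2 (1.25 equiv, the enantiomer that delivers the 7R product 10), 7 (2.6 equiv), PhCl, 45 °C, 20 mbar (AcOH removed); then 6, CHCl3, −30 → 0 °C; then TFA (0.1 equiv), 4 Å MS, rt
Reagents that add atoms: none
Why: Proposed new method: a reagent-controlled, face-selective Wessely-type acyloxylative dearomatization in which a phenol oxygen of 6 exchanges onto the trivalent iodine centre of the C2-symmetric iodane 8, whose lactamide N–H groups hold the remaining octadecanoate by hydrogen bonding and deliver it to one face of the methyl-bearing carbon between the two phenolic oxygens (the most electron-rich ring carbon) as the iodoarene leaves, giving 9 with C7 set by the reagent (C3 is too remote to matter, and any 7S epimer is a separable diastereomer), after which the vinylogous acid of 9 condenses with the side-chain hydroxyl under acid catalysis to close the pyran (C1–O2 bond); the closest known reactions are the racemic Wessely acetoxylation of o-methylphenols with Pb(OAc)4 or PhI(OAc)2, the chiral-iodoarene Kita spirolactonization of naphthols, and the copper–sparteine–O2 hydroxylative dearomatization used for azaphilones.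

## Compound list

1 | 2,4-dimethoxy-3-methylbenzaldehyde | COc1ccc(C=O)c(OC)c1C | starting material
2 | (R)-propylene oxide, (2R)-2-methyloxirane | C[C@@H]1CO1 | starting material
3 | lithium (2,4-dimethoxy-3-methylphenyl){[2-(dimethylamino)ethyl](methyl)amino}methanolate (carbinol centre uncontrolled) | [Li]OC(N(C)CCN(C)C)c1ccc(OC)c(C)c1OC | intermediate
4 | lithium (6-lithio-2,4-dimethoxy-3-methylphenyl){[2-(dimethylamino)ethyl](methyl)amino}methanolate | [Li]OC(N(C)CCN(C)C)c1c([Li])cc(OC)c(C)c1OC | intermediate
5 | (3R)-6,8-dimethoxy-3,7-dimethyl-3,4-dihydro-1H-isochromen-1-ol (lactol, both C1 epimers; ring-chain tautomer of 6-[(2R)-2-hydroxypropyl]-2,4-dimethoxy-3-methylbenzaldehyde) | COc1cc2C[C@@H](C)OC(O)c2c(OC)c1C | intermediate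
6 | 2,4-dihydroxy-6-[(2R)-2-hydroxypropyl]-3-methylbenzaldehyde (open form; equilibrates with its lactol, and both react alike in step 3) | C[C@@H](O)Cc1cc(O)c(C)c(O)c1C=O | intermediate
7 | octadecanoic (stearic) acid | CCCCCCCCCCCCCCCCCC(=O)O | starting material
8 | {2,6-bis[(1-oxo-1-[(2,4,6-trimethylphenyl)amino]propan-2-yl)oxy]phenyl}-λ3-iodanediyl bis(octadecanoate) (C2-symmetric, one enantiomer; hand not drawn here or for the diacetate) | CCCCCCCCCCCCCCCCCC(=O)OI(OC(=O)CCCCCCCCCCCCCCCCC)c1c(OC(C)C(=O)Nc2c(C)cc(C)cc2C)cccc1OC(C)C(=O)Nc1c(C)cc(C)cc1C | intermediate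
9 | (1S)-3-formyl-2-hydroxy-4-[(2R)-2-hydroxypropyl]-1-methyl-6-oxocyclohexa-2,4-dien-1-yl octadecanoate (same spatial arrangement at the acyloxy carbon as C7 of 10; the descriptor differs only because the priorities of the two flanking carbons swap) | CCCCCCCCCCCCCCCCCC(=O)O[C@]1(C)C(=O)C=C(C[C@@H](C)O)C(C=O)=C1O | intermediate
10 | (3R,7R)-3,7-dimethyl-6,8-dioxo-4,6,7,8-tetrahydro-3H-isochromen-7-yl octadecanoate | CCCCCCCCCCCCCCCCCC(=O)O[C@]1(C)C(=O)C=C2C[C@@H](C)OC=C2C1=O | target

## Step count and risks

Total step count: 3. Longest linear sequence: 3 steps (1 → 5 → 6 → 10).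

Most likely to fail, in this order: step 3, step 1, step 2.

Step 3 (the new acyloxylative dearomatization) may give low face selectivity at C7, or acyloxylation at the unsubstituted ring carbon C5 with rearomatization. The fallback uses known chemistry, sets out from 6 and returns at 10. Compound 6 is hydroxylated at the methyl-bearing carbon by the copper–sparteine–dioxygen dearomatization ([Cu(MeCN)4]PF6, (−)-sparteine, O2, DIPEA, DMAP, CH2Cl2, −78 → −10 °C). Brief acid treatment (TFA cat.) closes the pyran to (3R,7R)-7-hydroxy-3,7-dimethyl-3,4-dihydro-6H-isochromene-6,8(7H)-dione F4. The tertiary alcohol is then acylated with octadecanoyl chloride (CCCCCCCCCCCCCCCCCC(=O)Cl), Et3N and DMAP in CH2Cl2 to give 10. (−)-Sparteine is chosen because, as I recall it, it gives the 7R series in non-halogenated azaphilones.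

Step 1 may suffer from competing lithiation at C5 or sluggish epoxide opening by the chelated aryllithium. The fallback sets out from 2 and returns at 5. The Grignard reagent of purchased 1-bromo-3,5-dimethoxybenzene (COc1cc(Br)cc(OC)c1; Mg, THF) opens 2 at its CH2 terminus with CuBr·SMe2 (10 mol%) at −30 → 0 °C to give (2R)-1-(3,5-dimethoxyphenyl)propan-2-ol F1. Double deprotonation with n-BuLi (2.2 equiv, THF, 0 °C) lithiates the carbon between the two methoxy groups, and iodomethane (1.05 equiv, −78 °C) gives (2R)-1-(3,5-dimethoxy-4-methylphenyl)propan-2-ol F2. Rieche formylation (Cl2CHOMe, TiCl4, CH2Cl2, −78 → 0 °C, aqueous work-up) at the free position ortho to the side chain gives 5.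

Step 2 may open the lactol ring at C3–O by bromide, which would erode the C3 configuration. The fallback removes the methyl groups before any aldehyde or lactol exists; it sets out from 2, runs through F1 and F2 as above, and returns at 6. F2 is demethylated (BBr3, CH2Cl2, −78 → 0 °C) to 5-[(2R)-2-hydroxypropyl]-2-methylbenzene-1,3-diol F3. F3 is formylated ortho to the side chain with triethyl orthoformate/TFA followed by aqueous HCl to give 6.

## Further compounds

F1 | step 1 | (2R)-1-(3,5-dimethoxyphenyl)propan-2-ol | C[C@@H](O)Cc1cc(OC)cc(OC)c1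
F2 | step 1 | (2R)-1-(3,5-dimethoxy-4-methylphenyl)propan-2-ol | C[C@@H](O)Cc1cc(OC)c(C)c(OC)c1
F3 | step 2 | 5-[(2R)-2-hydroxypropyl]-2-methylbenzene-1,3-diol | C[C@@H](O)Cc1cc(O)c(C)c(O)c1
F4 | step 3 | (3R,7R)-7-hydroxy-3,7-dimethyl-3,4-dihydro-6H-isochromene-6,8(7H)-dione | O[C@]1(C)C(=O)C=C2C[C@@H](C)OC=C2C1=O
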